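**Strategy.** Daucane numbering is used (cyclopentane C1–C5, cycloheptane C1, C5–C10). Everything rests on forming C5–C6 by a silicon-tethered radical cyclisation. The feature exploited is that, on the cyclopentane, the C4 oxygen and C6 are cis while C6 and C10 are trans across the C1–C5 fusion. A bromomethylsilyl ether of (R)-1-isopropyl-3-methylcyclopent-2-en-1-ol closes a temporary oxasilolane by attack of the silylmethyl radical (future C6) on C5; the C1 radical then takes an allyl group (C10, C9) from the opposite face, setting C5 and quaternary C1 at once. Tamao oxidation, methallylation, ring-closing metathesis (C8=C9), directed epoxidation and acylation complete the target.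

Key step: step 7

Remark: 3-methyl-2-methylenebutan-1-ol (1) is taken as purchasable; for the bicyclic compounds β means the face of the C1 methyl group.

**Step 1**
Reactants: 1 3-methyl-2-methylenebutan-1-ol; 2 tert-butyl hydroperoxide
Product: 3 [(2R)-2-isopropyloxiran-2-yl]methanol
Conditions: Ti(OiPr)4 (10 mol%), D-(−)-diethyl tartrate (12 mol%), tBuOOH, 4 Å MS, CH2Cl2, −20 °C
Reagents that add atoms: tert-butyl hydroperoxide 2, CC(C)(C)OO
Why: Sharpless asymmetric epoxidation of a 2-substituted allylic alcohol; the D-tartrate should deliver oxygen to the face that gives the R epoxide (by analogy with 2-methylallyl alcohol), which becomes C4 of the target.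

**Step 2**
Reactants: 3 [(2R)-2-isopropyloxiran-2-yl]methanol; 4 2-methylallylmagnesium chloride
Product: 5 (2R)-2-isopropyl-5-methylhex-5-ene-1,2-diol
Conditions: 4 (3 equiv), CuI (10 mol%), THF, −30 to 0 °C; aq NH4Cl
Reagents that add atoms: 2-methylallylmagnesium chloride 4, CC(=C)C[Mg]Cl
Why: Copper-catalysed SN2 opening of the epoxide at its unsubstituted CH2 carbon leaves the quaternary stereocentre untouched.

**Step 3**
Reactants: 5 (2R)-2-isopropyl-5-methylhex-5-ene-1,2-diol
Product: 6 (2R)-2-hydroxy-2-isopropyl-5-methylhex-5-enal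
Conditions: SO3·pyridine, DMSO, Et3N, CH2Cl2, 0 °C
Reagents that add atoms: none
Why: Parikh–Doering oxidation takes the primary alcohol to the aldehyde without glycol cleavage; the tertiary alcohol cannot be oxidised.

**Step 4**
Reactants: 6 (2R)-2-hydroxy-2-isopropyl-5-methylhex-5-enal; 7 methyltriphenylphosphonium bromide
Product: 8 (3R)-3-isopropyl-6-methylhepta-1,6-dien-3-ol
Conditions: 7 (2.5 equiv), KOtBu, THF, 0 °C to rt
Reagents that add atoms: methyltriphenylphosphonium bromide 7, C[P+](c1ccccc1)(c1ccccc1)c1ccccc1.[Br-]
Why: Wittig methylenation of the α-hydroxy aldehyde; excess ylide tolerates the free tertiary hydroxyl.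

**Step 5**
Reactants: 8 (3R)-3-isopropyl-6-methylhepta-1,6-dien-3-ol
Product: 9 (1R)-1-isopropyl-3-methylcyclopent-2-en-1-ol
Conditions: second-generation Grubbs catalyst (2 mol%), CH2Cl2, 40 °C
Reagents that add atoms: none
Why: Ring-closing metathesis of a vinyl and a 1,1-disubstituted alkene closes the cyclopentene with loss of ethene.

**Step 6**
Reactants: 9 (1R)-1-isopropyl-3-methylcyclopent-2-en-1-ol; 10 (bromomethyl)chlorodimethylsilane
Product: 11 (bromomethyl){[(1R)-1-isopropyl-3-methylcyclopent-2-en-1-yl]oxy}dimethylsilane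
Conditions: Et3N, DMAP (cat.), CH2Cl2, 0 °C; used crude
Reagents that add atoms: (bromomethyl)chlorodimethylsilane 10, C[Si](C)(Cl)CBr
Why: O-Silylation of the tertiary allylic alcohol with a small, reactive chlorosilane attaches the radical precursor to the C4 oxygen.

**Step 7**
Reactants: 11 (bromomethyl){[(1R)-1-isopropyl-3-methylcyclopent-2-en-1-yl]oxy}dimethylsilane; 12 allyltributylstannane
Product: 15 (3aR,4R,6aR)-4-allyl-6a-isopropyl-2,2,4-trimethylhexahydro-2H-cyclopenta[d][1,2]oxasilole, via silylmethyl radical 13 (not isolated), via cyclised tertiary radical 14 (not isolated)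
Conditions: 12 (3 equiv), AIBN (0.2 equiv, in portions), PhH (0.2 M), 80 °C
Reagents that add atoms: allyltributylstannane 12, C=CC[Sn](CCCC)(CCCC)CCCC
Why: Bu3Sn• abstracts bromine from 11 to give radical 13, which adds 5-exo-trig to C5 of the C5=C1 double bond, closing the five-membered 1-oxa-2-silacyclopentane ring by forming C5–C6 and leaving the tertiary C1 radical 14; 14 adds to allyltributylstannane and expels Bu3Sn•, which carries the chain. The closest known reaction types are the Nishiyama–Stork silicon-tethered radical cyclisation and the Keck radical allylation, joined here as a cyclisation–allyl-transfer cascade. The new ring can only be cis-fused, so the C4 stereocentre fixes C5 with C6 on the face of the C4 oxygen. The quaternary C1 centre is set by approach of the stannane to the convex face of bicyclic radical 14, anti to the new C5–C6 bond, which places the allyl group trans to C6 and the methyl group cis to it. The step needs cyclisation to outrun direct allylation of 13 (a fast 5-exo closure and a moderate stannane concentration should secure this) and 5-exo over 6-endo attack (secured by the disubstituted distal alkene carbon C1).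

**Step 8**
Reactants: 15 (3aR,4R,6aR)-4-allyl-6a-isopropyl-2,2,4-trimethylhexahydro-2H-cyclopenta[d][1,2]oxasilole; 16 hydrogen peroxide
Product: 17 (1R,2S,3R)-3-allyl-2-(hydroxymethyl)-1-isopropyl-3-methylcyclopentan-1-ol
Conditions: H2O2 (30%), KF, KHCO3, THF/MeOH, 40 °C
Reagents that add atoms: hydrogen peroxide 16, OO
Why: Tamao–Fleming oxidation of the cyclic alkoxysilane turns the C6–Si bond into C6–OH and frees the C4 hydroxyl; the terminal alkene is inert.

**Step 9**
Reactants: 17 (1R,2S,3R)-3-allyl-2-(hydroxymethyl)-1-isopropyl-3-methylcyclopentan-1-ol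
Product: 18 (1R,2R,5R)-5-allyl-2-hydroxy-2-isopropyl-5-methylcyclopentane-1-carbaldehyde
Conditions: Dess–Martin periodinane, NaHCO3, CH2Cl2, 0 °C; used at once
Reagents that add atoms: none
Why: Dess–Martin oxidation of the primary alcohol under buffered, non-basic conditions should avoid dehydration or retro-aldol cleavage of the β-hydroxy aldehyde.

**Step 10**
Reactants: 18 (1R,2R,5R)-5-allyl-2-hydroxy-2-isopropyl-5-methylcyclopentane-1-carbaldehyde; 4 2-methylallylmagnesium chloride
Product: 19 (1R,2S,3R)-3-allyl-2-[(1S)-1-hydroxy-3-methylbut-3-en-1-yl]-1-isopropyl-3-methylcyclopentan-1-ol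
Conditions: 4 (2.5 equiv), THF, −78 °C; aq NH4Cl
Reagents that add atoms: 2-methylallylmagnesium chloride 4, CC(=C)C[Mg]Cl
Why: Chelation-controlled Grignard addition: the magnesium alkoxide at C4 holds the aldehyde oxygen syn to it, and the nucleophile should enter anti to the quaternary C1, which gives the 6S carbinol (the Felkin–Anh model with C1 as the large group predicts the same face).

**Step 11**
Reactants: 19 (1R,2S,3R)-3-allyl-2-[(1S)-1-hydroxy-3-methylbut-3-en-1-yl]-1-isopropyl-3-methylcyclopentan-1-ol
Product: 20 jaeschkeanadiol (dauc-8-ene-4β,6α-diol)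
Conditions: second-generation Grubbs catalyst (5 mol%), CH2Cl2 (5 mM), 40 °C
Reagents that add atoms: none
Why: Ring-closing metathesis of the allyl and methallyl arms, which are trans on the cyclopentane, forms the trisubstituted C8=C9 bond and the trans-fused seven-membered ring.

**Step 12**
Reactants: 20 jaeschkeanadiol; 2 tert-butyl hydroperoxide
Product: 21 8α,9α-epoxydaucane-4β,6α-diol
Conditions: VO(acac)2 (5 mol%), tBuOOH, CH2Cl2, 0 °C to rt
Reagents that add atoms: tert-butyl hydroperoxide 2, CC(C)(C)OO
Why: Hydroxyl-directed vanadium-catalysed epoxidation: the homoallylic 6α-hydroxyl should deliver oxygen to the α face, which is also the face remote from the angular C1 methyl group.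

**Step 13**
Reactants: 21 8α,9α-epoxydaucane-4β,6α-diol; 22 3,4-dimethoxybenzoyl chloride
Product: 23 8α,9α-epoxy-4β-hydroxydaucan-6α-yl 3,4-dimethoxybenzoate (target)
Conditions: 22 (1.5 equiv), Et3N, DMAP, CH2Cl2, rt
Reagents that add atoms: 3,4-dimethoxybenzoyl chloride 22, COc1ccc(C(=O)Cl)cc1OC
Why: DMAP-catalysed acylation of the only secondary hydroxyl; the tertiary C4 hydroxyl does not acylate and the epoxide should survive the basic medium.

**Compound list**
1 | 3-methyl-2-methylenebutan-1-ol | CC(C)C(=C)CO | starting material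
2 | tert-butyl hydroperoxide | CC(C)(C)OO | starting material
3 | [(2R)-2-isopropyloxiran-2-yl]methanol | OC[C@]1(C(C)C)CO1 | intermediate
4 | 2-methylallylmagnesium chloride | CC(=C)C[Mg]Cl | starting material
5 | (2R)-2-isopropyl-5-methylhex-5-ene-1,2-diol | OC[C@](O)(C(C)C)CCC(C)=C | intermediate
6 | (2R)-2-hydroxy-2-isopropyl-5-methylhex-5-enal | O=C[C@](O)(C(C)C)CCC(C)=C | intermediate
7 | methyltriphenylphosphonium bromide | C[P+](c1ccccc1)(c1ccccc1)c1ccccc1.[Br-] | starting material
8 | (3R)-3-isopropyl-6-methylhepta-1,6-dien-3-ol | C=C[C@](O)(C(C)C)CCC(C)=C | intermediate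
9 | (1R)-1-isopropyl-3-methylcyclopent-2-en-1-ol | CC1=C[C@](O)(C(C)C)CC1 | intermediate
10 | (bromomethyl)chlorodimethylsilane | C[Si](C)(Cl)CBr | starting material
11 | (bromomethyl){[(1R)-1-isopropyl-3-methylcyclopent-2-en-1-yl]oxy}dimethylsilane | CC1=C[C@](O[Si](C)(C)CBr)(C(C)C)CC1 | intermediate
12 | allyltributylstannane | C=CC[Sn](CCCC)(CCCC)CCCC | starting material
13 | silylmethyl radical derived from 11 | CC1=C[C@](O[Si](C)(C)[CH2])(C(C)C)CC1 | intermediate
14 | cyclised tertiary C1 radical (cis-fused oxasilolane) | C[C]3CC[C@@](O[Si](C)(C)C2)(C(C)C)[C@H]23 | intermediate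
15 | (3aR,4R,6aR)-4-allyl-6a-isopropyl-2,2,4-trimethylhexahydro-2H-cyclopenta[d][1,2]oxasilole | C=CC[C@@]3(C)CC[C@@](O[Si](C)(C)C2)(C(C)C)[C@H]23 | intermediate
16 | hydrogen peroxide | OO | starting material
17 | (1R,2S,3R)-3-allyl-2-(hydroxymethyl)-1-isopropyl-3-methylcyclopentan-1-ol | C=CC[C@@]3(C)CC[C@@](O)(C(C)C)[C@@H]3CO | intermediate
18 | (1R,2R,5R)-5-allyl-2-hydroxy-2-isopropyl-5-methylcyclopentane-1-carbaldehyde | C=CC[C@@]3(C)CC[C@@](O)(C(C)C)[C@@H]3C=O | intermediate
19 | (1R,2S,3R)-3-allyl-2-[(1S)-1-hydroxy-3-methylbut-3-en-1-yl]-1-isopropyl-3-methylcyclopentan-1-ol | C=CC[C@@]3(C)CC[C@@](O)(C(C)C)[C@@H]3[C@@H](O)CC(C)=C | intermediate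
20 | jaeschkeanadiol (dauc-8-ene-4β,6α-diol) | O[C@H]2CC(C)=CC[C@@]3(C)CC[C@@](O)(C(C)C)[C@H]23 | intermediate
21 | 8α,9α-epoxydaucane-4β,6α-diol | O[C@H]2C[C@@]3(C)O[C@H]3C[C@@]3(C)CC[C@@](O)(C(C)C)[C@H]23 | intermediate
22 | 3,4-dimethoxybenzoyl chloride | COc1ccc(C(=O)Cl)cc1OC | starting material
23 | 8α,9α-epoxy-4β-hydroxydaucan-6α-yl 3,4-dimethoxybenzoate | COc1ccc(C(=O)O[C@H]2C[C@@]3(C)O[C@H]3C[C@@]3(C)CC[C@@](O)(C(C)C)[C@H]23)cc1OC | target

**Total step count:** 13. **Longest linear sequence:** 13 steps (1 to 23).

**Steps most likely to fail**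

Step 7. The risks are allyl transfer to the silylmethyl radical before it cyclises, slow allyl transfer to the electron-rich tertiary radical, and attack of the stannane on the wrong face of C1. The fallback is a polarity-matched version of the same ring closure with a temporary carbonyl group at C2. It sets out from 9: allylic oxidation of the only ring methylene next to the double bond (Rh2(cap)4, tBuOOH, CH2Cl2) should give the enone (R)-4-hydroxy-4-isopropyl-2-methylcyclopent-2-en-1-one F1. Silylation with 10 (Et3N, DMAP) gives its bromomethylsilyl ether F2. Under the conditions of step 7 the silylmethyl radical now adds to the enone β-carbon C5, and the electrophilic α-keto radical at C1 takes the allyl group from 12 more readily, giving the oxasilolane ketone F3. Tamao oxidation gives the keto diol F4. Its tosylhydrazone F5 (TsNHNH2, MeOH) is reduced with catecholborane and then NaOAc to the methylene compound, which is 17, where the route is rejoined.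

Step 10. The risks are poor facial selectivity at C6 if the magnesium chelate does not form, and dehydration or retro-aldol cleavage of the β-hydroxy aldehyde by the basic reagent. The fallback replaces substrate control by reagent control with a non-basic allylborane. It sets out from 18, which is treated at −78 °C with B-(2-methylallyl)diisopinocampheylborane, made from 4 and (−)-B-methoxydiisopinocampheylborane (the antipode from (+)-α-pinene, which should give the 6S carbinol), followed by ethanolamine work-up. It comes back at 19, and no new compound arises on this path (entry F0).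

Step 12. The risks are loss of facial selectivity and vanadium-promoted opening of the trisubstituted epoxide by the neighbouring hydroxyl groups. The fallback reverses the order so that steric control replaces directed control. It sets out from 20, which is acylated with 22 (Et3N, DMAP, CH2Cl2) to jaeschkeanadiol 6-(3,4-dimethoxybenzoate) F6. Buffered mCPBA (NaHCO3, CH2Cl2, 0 °C) should then epoxidise the C8=C9 bond from the α face, opposite the C1 methyl group, and the path comes back at 23.

**Further compounds**
F1 | step 7 | (R)-4-hydroxy-4-isopropyl-2-methylcyclopent-2-en-1-one | CC1=C[C@](O)(C(C)C)CC1=O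
F2 | step 7 | (R)-4-{[(bromomethyl)dimethylsilyl]oxy}-4-isopropyl-2-methylcyclopent-2-en-1-one | CC1=C[C@](O[Si](C)(C)CBr)(C(C)C)CC1=O
F3 | step 7 | 5-oxo derivative of oxasilolane 15 (4-allyl-6a-isopropyl-2,2,4-trimethylhexahydro-5H-cyclopenta[d][1,2]oxasilol-5-one, same configuration as 15) | C=CC[C@@]3(C)C(=O)C[C@@](O[Si](C)(C)C2)(C(C)C)[C@H]23
F4 | step 7 | 2-allyl-4-hydroxy-3-(hydroxymethyl)-4-isopropyl-2-methylcyclopentan-1-one (configuration as in 17) | C=CC[C@@]3(C)C(=O)C[C@@](O)(C(C)C)[C@@H]3CO
F5 | step 7 | tosylhydrazone of F4 | C=CC[C@@]3(C)C(=NNS(=O)(=O)c4ccc(C)cc4)C[C@@](O)(C(C)C)[C@@H]3CO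
F0 | step 10 | none | none
F6 | step 12 | jaeschkeanadiol 6-(3,4-dimethoxybenzoate) | COc1ccc(C(=O)O[C@H]2CC(C)=CC[C@@]3(C)CC[C@@](O)(C(C)C)[C@H]23)cc1OC
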